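The readings stem from a simulated flask for an exercise.

**The ratio.** The free catalyst of Friday's run stands to that of Sunday's run as 3.00 to one, and I started from that ratio.

| setting | Tuesday's | Sunday's | Saturday's | Friday's |
|---|---|---|---|---|
| starting material | 0.800 M | 0.400 M | 1.20 M | 0.260 M |
| free catalyst | 0.0800 M | 0.0800 M | 0.0800 M | 0.240 M |
| time |  |  |  | 11 min |

| run | time / min | [target] / M |
|---|---|---|
| Tuesday's run | 0.44 | 0.0308 |
| Tuesday's run | 0.98 | 0.0793 |
| Tuesday's run | 2.2 | 0.1856 |
| Tuesday's run | 4.9 | 0.3343 |
| Tuesday's run | 11 | 0.4573 |
| Sunday's run | 0.44 | 0.0122 |
| Sunday's run | 0.98 | 0.0401 |
| Sunday's run | 2.2 | 0.0921 |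
| Sunday's run | 4.9 | 0.1727 |
| Sunday's run | 11 | 0.2627 |
| Saturday's run | 0.44 | 0.0434 |
| Saturday's run | 0.98 | 0.1219 |
| Saturday's run | 2.2 | 0.2664 |
| Saturday's run | 4.9 | 0.4786 |
| Saturday's run | 11 | 0.6222 |

(readings scatter by 0.002 M)

* how the opening rate goes with [starting material] round the charge of the Tuesday's run: the exponent of the rate at two percent of starting material gone to target (one fixed amount of target, the same in the runs compared)
* the Sunday's run starts with 0.400 M less of starting material than the Tuesday's run, and with no target. Compared where both hold the same amount of starting material, once fifteen percent of what the Sunday's run was charged with has turned into target, is the Sunday's run faster, slower or alike (within a tenth)?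
* target in the Friday's run at 11 min, as a share of the starting material charged

- Overall: starting material -> target, with free catalyst as catalyst.
- Constant volume, constant temperature.
- An order is taken over about fifteen percent of the charge, up and down.

**The number.** I reckoned in fractions of the charge and counted what I call the exposure: the natural logarithm of the charge over what remains of it. If the catalyst holds, starting material falls in pseudo-first-order fashion, and each unit of exposure leaves a share of one over e. Sunday's run reached 1.07 at 11 min. Tuesday's, Sunday's and Saturday's runs had the same charge of free catalyst, so taking exposure as proportional to free catalyst was my assumption, not a reading. The exposure of Friday's run at that time, the catalyst ratio times Sunday's exposure, then came to 3.21. That left 4.04% of the charge and gave 96.0% as target.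

**The test.** One number was not quite enough. At equal free catalyst, the exposure at 11 min was 0.731 in Saturday's run and 0.848 in Tuesday's, both lower than Sunday's, and across these runs it fell as the target read at that time rose. My reckoning put 0.249 M of target in Friday's run at 11 min, a little less than the 0.2627 M read in Sunday's run at that time. I held 96.0% as the high side of my reckoning.

**The forecast.** The forecast gave 94% (range 80% to 99%), an order of 0.9 and faster for Sunday's run, remarking: “The catalyst order is untested.”

**The result.** Friday's run gave 94.9%, the order was 0.77, and Sunday's run was faster.

    active catalyst + starting material → target + active catalyst (1.644 M⁻¹ min⁻¹)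
    free catalyst → active catalyst (5.634 min⁻¹)
    active catalyst + target → spent catalyst + target (0.4662 M⁻¹ min⁻¹)

**The exposure.** Friday's share means an exposure of 2.97, lower than my 3.21. Where Sunday's and Tuesday's runs held the same starting material, Sunday's rate was 4.8 times Tuesday's. My exposure of 3.21, scaled to 0.0800 M of free catalyst and spread evenly over 11 min, reaches 0.693, the mark of half the charge, at 7.13 min. Tuesday's run stood there at 7.04 min, and Saturday's at 9.20 min.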